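**Retrosynthetic overview**

1. The target is reached last by a thermal 1,2-interchange of the two ring halogens in its trans-diaxial isomer, which carries Cl at C4 and Br at C5 of the cyclohexane ring (numbering: C1 carbinol, C2 the oxanyl-bearing CH, C5 the methyl/halogen carbon).
2. That isomer comes from an acyclic (2S,4R)-2-oxanyl-4-chloro-5-methylhex-5-enal by a Prins (cation–olefin) closure of C1–C6 with bromide capture at C5. The enabling feature is that C1–OH and the quaternary C5 stand 1,3 across the C6 methylene (a 1,3-halohydrin) with the second halogen on C4, so an aldehyde carbon (C1) and a 2-methylallyl chloride unit (C4–C5=C6) map onto the ring; the tertiary cation at the methyl-bearing carbon echoes the bisabolyl cation of the biosynthesis.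
3. The aldehyde comes from a prenylated oxanylacetic acid derivative: C4–Cl by Shi epoxidation, epoxide-to-allylic-alcohol isomerisation and SN2 chlorination of the prenyl group; C2 by Evans alkylation.
4. The oxane ring is made first, by bromoetherification of (S)-linalool, whose vinyl group becomes the acetic acid arm.
5. Ring order: oxane (step 1), then cyclohexane (step 13).

Key step: step 13

Remark: (S)-(+)-linalool of high enantiomeric purity and the L-fructose-derived (ent) Shi ketone are taken as purchasable.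

**Route**

Step 1
Reactants: 1 (S)-(+)-linalool
Product: 2 (3R,6S)-3-bromo-6-ethenyl-2,2,6-trimethyloxane
Conditions: 2,4,4,6-tetrabromocyclohexa-2,5-dien-1-one (TBCO), MeNO2, 0 °C → rt; chromatography
Reagents that add atoms: 2,4,4,6-tetrabromocyclohexa-2,5-dien-1-one, O=C1C(Br)=CC(Br)(Br)C=C1Br
Why: Bromoetherification (bromonium ion opened 6-endo at the more substituted carbon by the tertiary hydroxyl through a chair with equatorial bromine): C6 is carried over from linalool, whereas the new C3 centre is only weakly biased because vinyl and methyl are of similar size, so the (3R,6S) isomer is expected together with its C3 epimer and oxolane regioisomers and is separated by chromatography.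

Step 2
Reactants: 2 (3R,6S)-3-bromo-6-ethenyl-2,2,6-trimethyloxane
Product: 4 2-[(2S,5R)-5-bromo-2,6,6-trimethyloxan-2-yl]ethan-1-ol, via B-alkyl-9-BBN adduct 3 (not isolated)
Conditions: 9-BBN, THF, 0 °C → rt; then NaOH, H2O2, H2O, 0 °C
Reagents that add atoms: hydrogen peroxide, OO
Why: Hydroboration–oxidation: the bulky borane places boron on the terminal carbon of the vinyl group next to the quaternary centre and oxidation with retention gives the primary alcohol, no stereocentre being touched.

Step 3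
Reactants: 4 2-[(2S,5R)-5-bromo-2,6,6-trimethyloxan-2-yl]ethan-1-ol
Product: 6 2-[(2S,5R)-5-bromo-2,6,6-trimethyloxan-2-yl]acetic acid, via aldehyde 5 (not isolated)
Conditions: TEMPO (cat.), PhI(OAc)2, MeCN/H2O, rt
Reagents that add atoms: water, O
Why: TEMPO/PhI(OAc)2 oxidation in aqueous acetonitrile takes the primary alcohol through the aldehyde hydrate to the carboxylic acid under near-neutral conditions that leave the secondary bromide and the ether untouched.

Step 4
Reactants: 6 2-[(2S,5R)-5-bromo-2,6,6-trimethyloxan-2-yl]acetic acid; 7 (S)-4-benzyl-1,3-oxazolidin-2-one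
Product: 9 (4S)-4-benzyl-3-{2-[(2S,5R)-5-bromo-2,6,6-trimethyloxan-2-yl]acetyl}-1,3-oxazolidin-2-one, via pivalic mixed anhydride 8 (not isolated)
Conditions: t-BuCOCl, Et3N, THF, −20 °C; then 7, LiCl, −20 °C → rt
Reagents that add atoms: none
Why: N-acylation of the oxazolidinone through the pivalic mixed anhydride with LiCl/Et3N activation is the standard entry to Evans imides.

Step 5
Reactants: 9 (4S)-4-benzyl-3-{2-[(2S,5R)-5-bromo-2,6,6-trimethyloxan-2-yl]acetyl}-1,3-oxazolidin-2-one; 10 1-bromo-3-methylbut-2-ene (prenyl bromide)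
Product: 12 (4S)-4-benzyl-3-[(2S)-2-[(2S,5R)-5-bromo-2,6,6-trimethyloxan-2-yl]-5-methylhex-4-enoyl]-1,3-oxazolidin-2-one, via sodium enolate 11 (not isolated)
Conditions: NaN(SiMe3)2, THF, −78 °C; then 10, −78 → −40 °C
Reagents that add atoms: none
Why: Evans asymmetric alkylation: the chelated (Z)-sodium enolate is attacked by the allylic bromide on the face opposite the benzyl group, which sets C2 of the side chain as (S) under auxiliary control.

Step 6
Reactants: 12 (4S)-4-benzyl-3-[(2S)-2-[(2S,5R)-5-bromo-2,6,6-trimethyloxan-2-yl]-5-methylhex-4-enoyl]-1,3-oxazolidin-2-one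
Product: 13 (2R)-2-[(2S,5R)-5-bromo-2,6,6-trimethyloxan-2-yl]-5-methylhex-4-en-1-ol
Conditions: LiBH4, H2O (1 equiv), Et2O, 0 °C
Reagents that add atoms: none
Why: Reductive removal of the auxiliary: LiBH4 reduces the exocyclic imide carbonyl to the primary alcohol without touching the hindered secondary bromide or epimerising the α-centre (the descriptor changes from S to R only through CIP priorities).

Step 7
Reactants: 13 (2R)-2-[(2S,5R)-5-bromo-2,6,6-trimethyloxan-2-yl]-5-methylhex-4-en-1-ol
Product: 14 tert-butyl{[(2R)-2-[(2S,5R)-5-bromo-2,6,6-trimethyloxan-2-yl]-5-methylhex-4-en-1-yl]oxy}dimethylsilane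
Conditions: TBSCl, imidazole, DMF, rt
Reagents that add atoms: tert-butyl(chloro)dimethylsilane, CC(C)(C)[Si](C)(C)Cl
Why: Silyl ether formation protects the primary hydroxyl so that it cannot open the epoxide made in the next step.

Step 8
Reactants: 14 tert-butyl{[(2R)-2-[(2S,5R)-5-bromo-2,6,6-trimethyloxan-2-yl]-5-methylhex-4-en-1-yl]oxy}dimethylsilane
Product: 15 tert-butyl{[(2R)-2-[(2S,5R)-5-bromo-2,6,6-trimethyloxan-2-yl]-3-[(2S)-3,3-dimethyloxiran-2-yl]propyl]oxy}dimethylsilane
Conditions: ent-Shi ketone (L-fructose-derived, 30 mol%), Oxone (2KHSO5·KHSO4·K2SO4), K2CO3, Bu4NHSO4, MeCN/dimethoxymethane/aq. Na2B4O7 buffer, 0 °C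
Reagents that add atoms: potassium peroxymonosulfate, [K+].[O-]S(=O)(=O)OO
Why: Shi epoxidation: the dioxirane of the L-fructose-derived ketone attacks the only alkene through the spiro transition state and should give the (S)-epoxide under reagent control (the D-fructose-derived ketone gives the (R)-epoxide of such prenyl termini).

Step 9
Reactants: 15 tert-butyl{[(2R)-2-[(2S,5R)-5-bromo-2,6,6-trimethyloxan-2-yl]-3-[(2S)-3,3-dimethyloxiran-2-yl]propyl]oxy}dimethylsilane
Product: 16 (3S,5R)-5-[(2S,5R)-5-bromo-2,6,6-trimethyloxan-2-yl]-6-[(tert-butyldimethylsilyl)oxy]-2-methylhex-1-en-3-ol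
Conditions: Et2Al(TMP) [from Et2AlCl and lithium 2,2,6,6-tetramethylpiperidide, itself from the amine and n-BuLi], toluene, 0 °C
Reagents that add atoms: none
Why: Base-induced epoxide-to-allylic-alcohol isomerisation: the bulky aluminium amide binds the epoxide oxygen and removes a proton from the less hindered methyl group, so the C–O bond at the secondary carbon, and with it the (S) configuration, is untouched.

Step 10
Reactants: 16 (3S,5R)-5-[(2S,5R)-5-bromo-2,6,6-trimethyloxan-2-yl]-6-[(tert-butyldimethylsilyl)oxy]-2-methylhex-1-en-3-ol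
Product: 17 tert-butyl{[(2R,4R)-2-[(2S,5R)-5-bromo-2,6,6-trimethyloxan-2-yl]-4-chloro-5-methylhex-5-en-1-yl]oxy}dimethylsilane
Conditions: PPh3, hexachloroacetone, CH2Cl2, −20 → 0 °C
Reagents that add atoms: hexachloroacetone, ClC(Cl)(Cl)C(=O)C(Cl)(Cl)Cl
Why: Appel-type chlorination with PPh3/hexachloroacetone: the oxyphosphonium salt of the secondary allylic alcohol is displaced by chloride in an SN2 manner with inversion and little allylic transposition, turning the (S) carbinol into the (R) chloride.

Step 11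
Reactants: 17 tert-butyl{[(2R,4R)-2-[(2S,5R)-5-bromo-2,6,6-trimethyloxan-2-yl]-4-chloro-5-methylhex-5-en-1-yl]oxy}dimethylsilane
Product: 18 (2R,4R)-2-[(2S,5R)-5-bromo-2,6,6-trimethyloxan-2-yl]-4-chloro-5-methylhex-5-en-1-ol
Conditions: HF·pyridine, pyridine, THF, 0 °C → rt
Reagents that add atoms: none
Why: Fluoride-mediated desilylation under buffered, weakly acidic conditions spares the allylic chloride and the secondary bromide.

Step 12
Reactants: 18 (2R,4R)-2-[(2S,5R)-5-bromo-2,6,6-trimethyloxan-2-yl]-4-chloro-5-methylhex-5-en-1-ol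
Product: 19 (2S,4R)-2-[(2S,5R)-5-bromo-2,6,6-trimethyloxan-2-yl]-4-chloro-5-methylhex-5-enal
Conditions: Dess–Martin periodinane, pyridine, CH2Cl2, 0 °C → rt
Reagents that add atoms: none
Why: Dess–Martin oxidation gives the α-branched aldehyde under non-basic, non-epimerising conditions (the descriptor at C2 changes to S only through CIP priorities).

Step 13
Reactants: 19 (2S,4R)-2-[(2S,5R)-5-bromo-2,6,6-trimethyloxan-2-yl]-4-chloro-5-methylhex-5-enal
Product: 20 (1S,2R,4R,5R)-5-bromo-2-[(2S,5R)-5-bromo-2,6,6-trimethyloxan-2-yl]-4-chloro-5-methylcyclohexan-1-ol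
Conditions: TiBr4 (1.2 equiv), CH2Cl2 (high dilution), −78 °C; then pH 7 buffer
Reagents that add atoms: titanium tetrabromide, Br[Ti](Br)(Br)Br
Why: TiBr4 binds the aldehyde oxygen (probably together with the oxane oxygen as a six-membered chelate), the CH2 terminus of the 1,1-disubstituted alkene attacks the activated carbonyl carbon, and the tertiary cyclohexyl cation formed at the methyl-bearing carbon is quenched by bromide handed over from the titanium alkoxide, i.e. a Prins cyclisation with halide capture. The closest known reaction type is the Lewis acid-mediated cyclisation of 5-methylhex-5-enals to cis-3-halo-3-methylcyclohexanols (the carbonyl-ene manifold interrupted by halide). The cyclohexane ring closes through a chair in a 6-endo-trig mode with respect to the alkene (exo with respect to the carbonyl), C1–C6 being the only new C–C bond. The carbinol centre C1 is set by that chair, with the bulky oxanyl group at C2 equatorial and the O–Ti bond axial beside the developing cation; C5 is set by delivery of bromide from the O–Ti–Br unit to the face syn to oxygen, which is also the face anti to the axial C4–Cl bond, so that OH, Br and Cl all end axial. The step needs bromide capture to beat proton loss (ene product) and needs the allylic chloride to survive; −78 °C, a non-basic bromide-rich Lewis acid and the inductively deactivated, slowly ionising secondary allylic chloride should secure this. The (2S,4R) pairing of the substrate allows an equatorial oxanyl group and an axial chlorine (no A(1,2) strain with the vinylic methyl) in one and the same chair, so the control elements reinforce each other.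

Step 14
Reactants: 20 (1S,2R,4R,5R)-5-bromo-2-[(2S,5R)-5-bromo-2,6,6-trimethyloxan-2-yl]-4-chloro-5-methylcyclohexan-1-ol
Product: 21 (1S,2R,4S,5S)-4-bromo-2-[(2S,5R)-5-bromo-2,6,6-trimethyloxan-2-yl]-5-chloro-5-methylcyclohexan-1-ol
Conditions: chlorobenzene, 130 °C, sealed tube, dark
Reagents that add atoms: none
Why: Thermal diaxial-to-diequatorial rearrangement of a trans-vicinal dihalide (dyotropic 1,2-interchange through a bridged halonium–halide ion pair, known for trans-diaxial bromochlorides of steroids and terpenoids): the anti-periplanar axial Br (C5) and Cl (C4) exchange places, each on its own face, which inverts C4 and C5 stereospecifically and should be driven by relief of the syn-diaxial Br/OH contact, the smaller chlorine ending on the tertiary carbon.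

**Compound list**

1 | (S)-(+)-linalool, (3S)-3,7-dimethylocta-1,6-dien-3-ol | CC(C)=CCC[C@](C)(O)C=C | starting material
2 | (3R,6S)-3-bromo-6-ethenyl-2,2,6-trimethyloxane | CC1(C)O[C@](C)(C=C)CC[C@H]1Br | intermediate
3 | 9-{2-[(2R,5R)-5-bromo-2,6,6-trimethyloxan-2-yl]ethyl}-9-borabicyclo[3.3.1]nonane (same geometry as 2; descriptor changed by CIP priorities) | CC1(C)O[C@](C)(CCB2C3CCCC2CCC3)CC[C@H]1Br | intermediate (not isolated)
4 | 2-[(2S,5R)-5-bromo-2,6,6-trimethyloxan-2-yl]ethan-1-ol | CC1(C)O[C@](C)(CCO)CC[C@H]1Br | intermediate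
5 | 2-[(2S,5R)-5-bromo-2,6,6-trimethyloxan-2-yl]acetaldehyde | CC1(C)O[C@](C)(CC=O)CC[C@H]1Br | intermediate (not isolated)
6 | 2-[(2S,5R)-5-bromo-2,6,6-trimethyloxan-2-yl]acetic acid | CC1(C)O[C@](C)(CC(O)=O)CC[C@H]1Br | intermediate
7 | (S)-4-benzyl-1,3-oxazolidin-2-one | O=C1N[C@@H](Cc2ccccc2)CO1 | starting material
8 | 2-[(2S,5R)-5-bromo-2,6,6-trimethyloxan-2-yl]acetic 2,2-dimethylpropanoic anhydride | CC1(C)O[C@](C)(CC(=O)OC(=O)C(C)(C)C)CC[C@H]1Br | intermediate (not isolated)
9 | (4S)-4-benzyl-3-{2-[(2S,5R)-5-bromo-2,6,6-trimethyloxan-2-yl]acetyl}-1,3-oxazolidin-2-one | CC1(C)O[C@](C)(CC(=O)N2[C@@H](Cc3ccccc3)COC2=O)CC[C@H]1Br | intermediate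
10 | 1-bromo-3-methylbut-2-ene (prenyl bromide) | CC(C)=CCBr | starting material
11 | sodium (Z)-1-[(4S)-4-benzyl-2-oxo-1,3-oxazolidin-3-yl]-2-[(2S,5R)-5-bromo-2,6,6-trimethyloxan-2-yl]ethen-1-olate | CC1(C)O[C@](C)(/C=C(\[O-])N2[C@@H](Cc3ccccc3)COC2=O)CC[C@H]1Br.[Na+] | intermediate (not isolated)
12 | (4S)-4-benzyl-3-[(2S)-2-[(2S,5R)-5-bromo-2,6,6-trimethyloxan-2-yl]-5-methylhex-4-enoyl]-1,3-oxazolidin-2-one | CC1(C)O[C@](C)([C@@H](C(=O)N2[C@@H](Cc3ccccc3)COC2=O)CC=C(C)C)CC[C@H]1Br | intermediate
13 | (2R)-2-[(2S,5R)-5-bromo-2,6,6-trimethyloxan-2-yl]-5-methylhex-4-en-1-ol | CC1(C)O[C@](C)([C@@H](CO)CC=C(C)C)CC[C@H]1Br | intermediate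
14 | tert-butyl{[(2R)-2-[(2S,5R)-5-bromo-2,6,6-trimethyloxan-2-yl]-5-methylhex-4-en-1-yl]oxy}dimethylsilane | CC1(C)O[C@](C)([C@@H](CO[Si](C)(C)C(C)(C)C)CC=C(C)C)CC[C@H]1Br | intermediate
15 | tert-butyl{[(2R)-2-[(2S,5R)-5-bromo-2,6,6-trimethyloxan-2-yl]-3-[(2S)-3,3-dimethyloxiran-2-yl]propyl]oxy}dimethylsilane | CC1(C)O[C@](C)([C@@H](CO[Si](C)(C)C(C)(C)C)C[C@@H]2OC2(C)C)CC[C@H]1Br | intermediate
16 | (3S,5R)-5-[(2S,5R)-5-bromo-2,6,6-trimethyloxan-2-yl]-6-[(tert-butyldimethylsilyl)oxy]-2-methylhex-1-en-3-ol | CC1(C)O[C@](C)([C@@H](CO[Si](C)(C)C(C)(C)C)C[C@H](O)C(C)=C)CC[C@H]1Br | intermediate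
17 | tert-butyl{[(2R,4R)-2-[(2S,5R)-5-bromo-2,6,6-trimethyloxan-2-yl]-4-chloro-5-methylhex-5-en-1-yl]oxy}dimethylsilane | CC1(C)O[C@](C)([C@@H](CO[Si](C)(C)C(C)(C)C)C[C@@H](Cl)C(C)=C)CC[C@H]1Br | intermediate
18 | (2R,4R)-2-[(2S,5R)-5-bromo-2,6,6-trimethyloxan-2-yl]-4-chloro-5-methylhex-5-en-1-ol | CC1(C)O[C@](C)([C@@H](CO)C[C@@H](Cl)C(C)=C)CC[C@H]1Br | intermediate
19 | (2S,4R)-2-[(2S,5R)-5-bromo-2,6,6-trimethyloxan-2-yl]-4-chloro-5-methylhex-5-enal | CC1(C)O[C@](C)([C@@H](C=O)C[C@@H](Cl)C(C)=C)CC[C@H]1Br | intermediate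
20 | (1S,2R,4R,5R)-5-bromo-2-[(2S,5R)-5-bromo-2,6,6-trimethyloxan-2-yl]-4-chloro-5-methylcyclohexan-1-ol (OH, C5–Br and C4–Cl axial; oxanyl equatorial) | CC1(C)O[C@](C)([C@@H]2C[C@@H](Cl)[C@](C)(Br)C[C@@H]2O)CC[C@H]1Br | intermediate
21 | (1S,2R,4S,5S)-4-bromo-2-[(2S,5R)-5-bromo-2,6,6-trimethyloxan-2-yl]-5-chloro-5-methylcyclohexan-1-ol | CC1(C)O[C@](C)([C@@H]2C[C@H](Br)[C@@](C)(Cl)C[C@@H]2O)CC[C@H]1Br | target

**Step count and risks**

Total step count: 14. Longest linear sequence: 14 steps (1 to 21).

Steps most likely to fail: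

Step 13. Proton loss from the tertiary cation (ene pathway) or ionisation and halide exchange at the allylic chloride may outrun bromide capture, or bromide may be delivered to the wrong face of C5. The fallback sets out from 19 and separates C–C from C–Br bond formation. Me2AlCl (CH2Cl2, −78 → 0 °C), a proton-accepting Lewis acid, should give by carbonyl-ene cyclisation through the same chair the homoallylic alcohol (1S,2R,4R)-2-[(2S,5R)-5-bromo-2,6,6-trimethyloxan-2-yl]-4-chloro-5-methylidenecyclohexan-1-ol F1. Dry HBr (CH2Cl2, −78 °C, dark, radical inhibitor) should then add in the Markovnikov sense, bromide entering axially and anti to the axial C4–Cl bond. The fallback comes back to the route at 20.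

Step 14. Elimination of HBr from the tertiary bromide, or displacement or fragmentation started by the syn-axial hydroxyl, may outrun the halogen interchange, or the equilibrium may stop short of 21. The fallback sets out from 20 and moves the interchange to a compound without a free hydroxyl. Et3SiOTf/2,6-lutidine (CH2Cl2, −78 °C) should give {[(1S,2R,4R,5R)-5-bromo-2-[(2S,5R)-5-bromo-2,6,6-trimethyloxan-2-yl]-4-chloro-5-methylcyclohexyl]oxy}triethylsilane F2. Heating F2 in a polar non-nucleophilic medium (MeNO2, 90 °C), which favours the more polar diequatorial dihalide, should give {[(1S,2R,4S,5S)-4-bromo-2-[(2S,5R)-5-bromo-2,6,6-trimethyloxan-2-yl]-5-chloro-5-methylcyclohexyl]oxy}triethylsilane F3. HF·pyridine (THF, 0 °C) then comes back to the route at 21.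

Step 5. The neopentyl-type enolate may alkylate sluggishly, and β-elimination of the ring oxygen (opening of the oxane) may compete. The fallback sets out from 4 and uses an azaenolate at the aldehyde oxidation level. Dess–Martin oxidation gives aldehyde 5, isolated this time, and condensation with RAMP gives (E)-2-[(2S,5R)-5-bromo-2,6,6-trimethyloxan-2-yl]-N-[(2R)-2-(methoxymethyl)pyrrolidin-1-yl]ethan-1-imine F4. Deprotonation with LiN(i-Pr)2 (THF, 0 °C) and alkylation with 10 at −100 °C should give (1E,2R)-2-[(2S,5R)-5-bromo-2,6,6-trimethyloxan-2-yl]-N-[(2R)-2-(methoxymethyl)pyrrolidin-1-yl]-5-methylhex-4-en-1-imine F5; RAMP shows the same facial sense as the (S)-oxazolidinone. Two-phase hydrolysis with aqueous oxalic acid/Et2O should give (2S)-2-[(2S,5R)-5-bromo-2,6,6-trimethyloxan-2-yl]-5-methylhex-4-enal F6, and NaBH4 (MeOH, 0 °C) comes back to the route at 13.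

Further compounds
F1 | step 13 | (1S,2R,4R)-2-[(2S,5R)-5-bromo-2,6,6-trimethyloxan-2-yl]-4-chloro-5-methylidenecyclohexan-1-ol | CC1(C)O[C@](C)([C@@H]2C[C@@H](Cl)C(=C)C[C@@H]2O)CC[C@H]1Br
F2 | step 14 | {[(1S,2R,4R,5R)-5-bromo-2-[(2S,5R)-5-bromo-2,6,6-trimethyloxan-2-yl]-4-chloro-5-methylcyclohexyl]oxy}triethylsilane | CC1(C)O[C@](C)([C@@H]2C[C@@H](Cl)[C@](C)(Br)C[C@@H]2O[Si](CC)(CC)CC)CC[C@H]1Br
F3 | step 14 | {[(1S,2R,4S,5S)-4-bromo-2-[(2S,5R)-5-bromo-2,6,6-trimethyloxan-2-yl]-5-chloro-5-methylcyclohexyl]oxy}triethylsilane | CC1(C)O[C@](C)([C@@H]2C[C@H](Br)[C@@](C)(Cl)C[C@@H]2O[Si](CC)(CC)CC)CC[C@H]1Br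
F4 | step 5 | (E)-2-[(2S,5R)-5-bromo-2,6,6-trimethyloxan-2-yl]-N-[(2R)-2-(methoxymethyl)pyrrolidin-1-yl]ethan-1-imine | CC1(C)O[C@](C)(C/C=N/N2CCC[C@@H]2COC)CC[C@H]1Br
F5 | step 5 | (1E,2R)-2-[(2S,5R)-5-bromo-2,6,6-trimethyloxan-2-yl]-N-[(2R)-2-(methoxymethyl)pyrrolidin-1-yl]-5-methylhex-4-en-1-imine | CC1(C)O[C@](C)([C@@H](/C=N/N2CCC[C@@H]2COC)CC=C(C)C)CC[C@H]1Br
F6 | step 5 | (2S)-2-[(2S,5R)-5-bromo-2,6,6-trimethyloxan-2-yl]-5-methylhex-4-enal | CC1(C)O[C@](C)([C@@H](C=O)CC=C(C)C)CC[C@H]1Br
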